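**An impossible start.** Target cannot form at the first instant: it needs substrate and dissolved gas, and at the start none of the gas is dissolved. The gas phase feeds dissolved gas, which also slips reversibly into a dormant form, condenses with itself, or turns target into over-reacted product.

common to all: gas phase 63 mM (held)

| charge | substrate | remark | time |
|---|---|---|---|
| Monday's | 0.22 M | run made earlier |  |
| Wednesday's | 0.35 M | run made earlier |  |
| flask | 0.16 M |  | 8.0 min |

| run | time / min | target / % | substrate / % |
|---|---|---|---|
| Monday's | 0.833 | 17.5 | 82.6 |
| Monday's | 2.50 | 45.8 | 52.6 |
| Monday's | 4.00 | 64.3 | 34.1 |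
| Monday's | 6.00 | 79.2 | 19.3 |
| Monday's | 10.0 | 89.9 | 6.0 |
| Wednesday's | 2.00 | 37.2 | 61.4 |
| Wednesday's | 4.00 | 63.2 | 36.0 |
| Wednesday's | 6.00 | 77.9 | 20.6 |
| Wednesday's | 8.00 | 85.5 | 10.3 |
| Wednesday's | 10.0 | 89.7 | 6.7 |

(readings scatter by 0.5 percentage points)
- at the start none of the gas is dissolved
- steps under discussion: substrate + dissolved gas -> target; dissolved gas <-> dormant form; dissolved gas + target -> over-reacted product; gas phase <-> dissolved gas; 2 dissolved gas -> self-condensation product
- how much target there is at 8.0 min, in percent of the substrate charged
- the change that raises the amount of target at 8.0 min, in percent of the substrate charged most ("none" if none brings more than 2 percentage points) (spring / midnight / none)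
- amount of target at 8.0 min, in percent of the substrate charged, after midnight
- spring: doubling the transfer coefficient of the gas phase, all else as stated
- midnight: doubling the saturation concentration of gas phase, all else as stated

**First estimate.** Suppose c(dissolved gas) quickly reaches a steady level. Substrate then decays pseudo-first-order, and you need one number: the apparent constant, the fraction of substrate lost per minute at that gas level. Monday's run gives 0.281 min⁻¹.

**But the charge?** More substrate should drain the gas and slow the decay. Yet Wednesday's run, with the larger charge, gives 0.277 min⁻¹, so I use the same constant for this smaller charge.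

**But the lag?** Start from Monday's reading at 4.00 min, and the early delay drops out: substrate left at 8.0 min is 11.1%. Target is not simply the remainder, since Monday's balance falls short. Midway between its last two readings the gap is 2.8 percentage points, so I expect 86.1%.

**The two changes.** That same reading puts the lag at 0.176 min. Removing it entirely under spring gains about 0.54 points, less than the 2 points that counts. Under midnight, if the gas level doubles, substrate left is 1.22%. The loss more than doubles, though, since target also stands higher earlier: I get 7.2 points, and so 91.5%.

**The forecast.** It gives 86%, names midnight and puts that change at 91%, where I have 91.5%; it holds that “The rate scales with substrate, so gas supply is not limiting”.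

    substrate + dissolved gas → target (k = 0.0810 M⁻¹ s⁻¹)
    dissolved gas ⇌ dormant form (K = 0.890, k = 0.0230 s⁻¹)
    dissolved gas + target → over-reacted product (k = 0.00190 M⁻¹ s⁻¹)
    gas phase ⇌ dissolved gas, rate k4*(csat - [dissolved gas]) (kL = 0.160 s⁻¹)
    2 dissolved gas → self-condensation product (k = 0.0390 M⁻¹ s⁻¹)

**The result.** The flask gives 86.4% of target at 8.0 min. Midnight gives 91.1%, a gain of 4.7 points, against 0.76 points for spring. Dissolved gas in the flask stood at 86.7% of saturation by 0.800 min and 94.3% by 4.00 min. Substrate left at 8.0 min is 11%. Carried back from there with 0.281 min⁻¹, the same flask read at 3.0 min should hold 42.9% substrate, and it holds 45.1%.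

The data were computed for an exercise.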